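The numbers in the tables are calculated for an exercise; noise was put on by code.

**The decision.** I rank these flasks by one division, without stepping them through time.

| flask | J | G | remark | time |
|---|---|---|---|---|
| Friday's | 0.050 M | 0.0475 M | run made earlier |  |
| Monday's | 0.025 M | 0.0475 M | run made earlier |  |
| red | 0.050 M | 0.0475 M | everything together at the start | 30 min |
| teal | 0.050 M (fed, over 25 min) | 0.0475 M | all else is in the flask from the start; the feed brings no volume worth counting | 30 min |
| amber | 0.050 M (in portions, 3, over 25 min) | 0.0475 M | first portion at the start, last at 25 min | 30 min |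
| violet | 0.050 M | 0.0475 M (fed, over 6.0 min) | all else is in the flask from the start; the feed brings no volume worth counting | 30 min |
| ochre | 0.050 M | 0.0475 M (fed, over 25 min) | all else is in the flask from the start; the feed brings no volume worth counting | 30 min |

- Friday's (time / min: Z / %, E / %, J / %): 5.00: 1.5, 41.7, 33.4; 10.0: 5.8, 50.5, 18.5; 15.0: 11.3, 52.9, 10.8; 20.0: 15.0, 53.0, 7.2; 25.0: 22.1, 53.7, 4.5; 30.0: 21.8, 52.8, 5.5
- Monday's (time / min: Z / %, E / %, J / %): 1.50: 0, 14.2, 73.7; 3.00: 1.7, 20.5, 58.5; 5.00: 2.1, 26.4, 43.8; 6.00: 4.2, 29.0, 37.6; 8.00: 5.6, 32.1, 30.0; 10.0: 8.6, 32.4, 25.2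

(each reading ± 1 percentage point)

- the flask that comes out highest in share of Z in Z plus E, or "all alike" when all lie within 1.5 percentage points (red / teal / amber / violet / ochre / all alike)
- share of Z in Z plus E at the end, red
- share of Z in Z plus E at the end, teal
- share of Z in Z plus E at the end, amber
- share of Z in Z plus E at the end, violet
- share of Z in Z plus E at the end, ochre

- in percentages every species weighs as the J in it: one E counts as two
- the numbers in the tables scatter with a standard deviation of 1 percentage point

**The rule.** Friday's and Monday's runs hold the same G, but Monday's has half the J. At 10.0 min, the J gone elsewhere than into E, per J found in E, reads 0.614 on Friday and 1.31 on Monday, twice as much. So I take E to grow as cJ squared and the rest as cJ times cG, and their ratio follows cG/cJ. With equal constants the even split, my zero, falls at cG = 2cJ.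

**Branch number.** Friday's run opens at 0.475: this is the branch number b, cG over 2cJ, a selectivity factor with the constants taken equal. Monday's opens at 0.950. The readings, which sum up each run to 10.0 min, stand 1.29 and 1.38 times above these openings.

**My reckoning.** Red repeats Friday's recipe, so I expect the share in Friday's last reading, 29.2%. Amber's first portion is a third of the J, so amber opens at 1.42, higher than red. Ochre opens with its G still to come, so I put it low. I commit to amber on top, without having reckoned teal's cJ along its feed.

**The forecast.** It names amber: red 29.5%, teal 35%, amber 36.5%, violet 22%, ochre 12.5%, with “Amber edges ahead, though narrowly”.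

**The result.** Amber comes highest at 33.4%, against teal 31.8%, red 29.9%, violet 20.0% and ochre 9.27%. At 30.0 min amber still holds 22.5% of the J charged as J.

    J + G → X + Q (k = 2.02 L mol⁻¹ min⁻¹)
    X → Z (k = 0.0354 min⁻¹)
    2 J → E (k = 2.38 L mol⁻¹ min⁻¹)
    D ⇌ Q, rate k4*(cs4 - [Q]) while solid is left; crystals form when [Q] > cs4 (solubility = 0.760 mM, k = 0.446 min⁻¹)

Amber's last portion goes in at 25.0 min, onto 9.68% of the J charged and 63.8% of its own charge of G, so b just after it is 0.705, above red's opening of 0.475.

**A second flask.** Amber's recipe with 0.020 M of J opens at b = 3.56. If I take that b as Z plus X per E at the end, and borrow amber's fraction of Z in Z plus X at 30.0 min, 0.399, my rough estimate of the share is 58.7%. The computed flask gives 55.8%.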